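The target is an acyclic ester whose carbonyl carbon C1 lies between the C2–C3 ethylene tether of the 4-hydroxyphenyl ring and the oxygen of the hexacosyl chain. The plan cuts both bonds at C1 (C1–C2 and C1–O), so that C1 enters as carbon monoxide. Aldehyde 1 is methylenated to styrene 2; then 2, hexacosanol 3 and CO 4 are joined in one palladium hydride catalysed operation to the linear ester 5, with no ring and no stereocentre formed. The precursor 2 is a terminal vinylarene whose phenol is masked as a benzyl ether, removed at the end by hydrogenolysis to give 6.

Key step: step 2

Remark: the target is achiral and its O-alkyl group is taken as the unbranched C26 chain. An atom count of every structure (2 C15H14O, 3 C26H54O, 5 C42H68O3, 6 C35H62O3) showed nothing to correct. The benzyl ether is kept because free 4-vinylphenol oligomerises and an acyl mask would exchange with the fatty alcohol under acid. The alcohol 3 is made the limiting partner, with 2 in slight excess.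

Step 1
Reactants: 1 4-(benzyloxy)benzaldehyde
Product: 2 4-benzyloxystyrene [1-(benzyloxy)-4-ethenylbenzene]
Conditions: Ph3PCH3Br, KOtBu, THF, 0 °C to rt
Reagents that add atoms: methyltriphenylphosphonium bromide, C[P+](c1ccccc1)(c1ccccc1)c1ccccc1.[Br-]
Why: Wittig methylenation, in which the non-stabilised ylide made in the flask adds to the non-enolisable aryl aldehyde and the oxaphosphetane collapses to the terminal alkene and Ph3PO, the benzyl ether being inert to the base and no stereocentre arising.

Step 2
Reactants: 2 4-benzyloxystyrene (1.3 equiv); 3 1-hexacosanol (1.0 equiv); 4 carbon monoxide
Product: 5 hexacosyl 3-(4-benzyloxyphenyl)propanoate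
Conditions: Pd(OAc)2 (1 mol%), 1,2-bis(di-tert-butylphosphinomethyl)benzene (2 mol%), MeSO3H (4 mol%), CO (30 bar), toluene, 90 °C
Reagents that add atoms: none
Why: The cationic hydride [(P–P)Pd–H]+, generated from Pd(OAc)2, the bisphosphine and MeSO3H under CO, adds reversibly across the vinyl group of 2, so that the branched benzylic and the linear 2-arylethyl palladium alkyls interconvert by β-hydride elimination and re-addition; CO 4 then inserts into the linear alkyl and hexacosanol 3 cleaves the acylpalladium, which forms the C1–C2 and C1–O bonds and returns the hydride. The closest known reaction type is the palladium-catalysed linear hydroalkoxycarbonylation (hydroesterification) of vinylarenes with alcohols under bulky chelating bisphosphine and sulfonic acid co-catalysis, applied here with a long-chain primary alcohol as the limiting partner in toluene above its melting point. No ring is closed and no stereocentre is created, so only regioselectivity and chemoselectivity matter. The linear ester should win over the branched 2-arylpropanoate because the four tert-butyl groups of the wide-bite-angle chelate make CO insertion and alcoholysis slow at the congested benzylic alkyl, so the unhindered terminal vinyl group of 2 is funnelled through the primary alkyl (Curtin–Hammett control). Chemoselectivity rests on the low acid loading, which limits cationic oligomerisation of the electron-rich styrene, and on the benzyl ether, which masks the phenol and tolerates CO, hydride and dilute acid; all atoms of 2, 3 and 4 end up in 5.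

Step 3
Reactants: 5 hexacosyl 3-(4-benzyloxyphenyl)propanoate
Product: 6 hexacosyl 3-(4-hydroxyphenyl)propanoate
Conditions: H2 (1 atm), Pd/C (10 wt% Pd), THF–EtOAc, 40 °C
Reagents that add atoms: none
Why: Catalytic hydrogenolysis of the benzyl aryl ether on Pd/C frees the phenol, while the saturated primary alkyl ester and the benzene ring are inert at 1 atm and the warm solvent mixture keeps the waxy substrate dissolved.

Compound list
1 | 4-(benzyloxy)benzaldehyde | O=Cc1ccc(OCc2ccccc2)cc1 | starting material
2 | 4-benzyloxystyrene [1-(benzyloxy)-4-ethenylbenzene] | C=Cc1ccc(OCc2ccccc2)cc1 | intermediate
3 | 1-hexacosanol | CCCCCCCCCCCCCCCCCCCCCCCCCCO | starting material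
4 | carbon monoxide | [C-]#[O+] | starting material
5 | hexacosyl 3-(4-benzyloxyphenyl)propanoate | CCCCCCCCCCCCCCCCCCCCCCCCCCOC(=O)CCc1ccc(OCc2ccccc2)cc1 | intermediate
6 | hexacosyl 3-(4-hydroxyphenyl)propanoate | CCCCCCCCCCCCCCCCCCCCCCCCCCOC(=O)CCc1ccc(O)cc1 | target

Total step count: 3
Longest linear sequence: 3 steps (1 → 2 → 5 → 6)

Steps most likely to fail

1. Step 2. Carbonylation may run partly through the benzylic alkyl and give the branched ester. The sulfonic acid may start cationic oligomerisation of the electron-rich vinylarene or Markovnikov addition of the alcohol. Alcoholysis of the acylpalladium by the dilute fatty alcohol may be slow enough for the catalyst to fall out as zerovalent palladium. The fallback gives up the carbonylation and builds the three-carbon chain by condensation. It sets out from 1 and 3. Doebner–Knoevenagel condensation of 1 with malonic acid (pyridine, catalytic piperidine, 90 °C) passes through 2-(4-benzyloxybenzylidene)malonic acid F1, which decarboxylates in the flask to (E)-3-(4-benzyloxyphenyl)prop-2-enoic acid F2. Carbodiimide esterification of this acid with 3 (EDC·HCl, DMAP, CH2Cl2–THF, 40 °C) gives hexacosyl (E)-3-(4-benzyloxyphenyl)prop-2-enoate F3. Hydrogenation under the conditions of step 3 then saturates the alkene and cleaves the benzyl ether in the same operation, so the fallback comes back to the route at 6.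

2. Step 3. Hydrogenolysis may stall through poisoning of the catalyst by phosphine or sulfonate residues carried over from step 2, or through deposition of the waxy substrate on the catalyst. The fallback replaces reductive cleavage by Lewis-acid cleavage. It sets out from 5: BCl3 with pentamethylbenzene as benzyl-cation scavenger, in dilute CH2Cl2 at −20 to 0 °C, should remove the benzyl group without touching the primary alkyl ester, and it comes back at 6. It makes no new compound (entry F0).

3. Step 1. The ylide may be quenched by moisture, and the styrene may be lost by polymerisation on concentration or be hard to free from the phosphine oxide. The fallback is a Peterson olefination and sets out from 1. Addition of Me3SiCH2MgCl (THF, 0 °C) gives racemic 1-(4-benzyloxyphenyl)-2-(trimethylsilyl)ethanol F4. Elimination with KH in THF at rt then delivers the terminal alkene under basic, non-cationic conditions, and the fallback comes back at 2.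

Further compounds
F1 | step 2 | 2-(4-benzyloxybenzylidene)malonic acid | OC(=O)C(=Cc1ccc(OCc2ccccc2)cc1)C(=O)O
F2 | step 2 | (E)-3-(4-benzyloxyphenyl)prop-2-enoic acid | OC(=O)/C=C/c1ccc(OCc2ccccc2)cc1
F3 | step 2 | hexacosyl (E)-3-(4-benzyloxyphenyl)prop-2-enoate | CCCCCCCCCCCCCCCCCCCCCCCCCCOC(=O)/C=C/c1ccc(OCc2ccccc2)cc1
F0 | step 3 | none | none
F4 | step 1 | 1-(4-benzyloxyphenyl)-2-(trimethylsilyl)ethanol (racemic) | C[Si](C)(C)CC(O)c1ccc(OCc2ccccc2)cc1
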